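A living end in this flask adds a unit of E about once in 4.55 h, and that slowness is what the argument turns on.

E 2.0 M; L 5 mol%; Q 16 mM; time 40 h

    E + L → D + J (k1 = 0.18 L mol⁻¹ h⁻¹)
    E + D → J + D, rate k2*[D]*[E] (k2 = 0.11 L mol⁻¹ h⁻¹)
    D → G (k3 = 0.12 h⁻¹)
    L + Q → L.Q (k4 = 860 L mol⁻¹ h⁻¹)

- whether the average number of monomer units in a chain (chains begun, living or dead) reaches 10 by 40 h (yes / no)
- average number of monomer units in a chain (chains begun, living or dead) at 40 h

- the average divides the monomer in chains by the number of chains begun, living and dead together
- run time (flask): 40 h

Two chemists dispute the flask before it is run. The first counts chains. Q takes L with a half-life of 0.050 h, while E starts chains from L with one of 1.93 h, so Q removes 16.0% of the L charged. The remaining 84.0% starts chains, and if their ends stay alive and share out the E, each gets 23.8 units, which is above the wanted 10.0.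

The second chemist answers that D goes to G with a half-life of 5.8 h, so an end has two moves, adding a unit or dying. Each runs at a steady rate per end, and growth is pseudo-first-order while E stands near its charge. Take the even case as the zero of the scale: with equal rates an end is a fair coin and adds one unit on average after its first. Any other ratio gives that ratio in added units. At the full charge of E this gives 1.83 for the growth odds, the rate at which an end adds a unit over the rate at which it dies.

I side with the second chemist and commit to 2.83, a top mark, since E falls as it is used. That stays below 10.0, so my answer on reaching it is no.

The forecast takes the same side: no, and 2.7, between 2.5 and 3, which is lower than my mark. Its grounds: “the living ends die in about 8 h, so by 40 h nearly all chains are dead”.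

The flask gives no and 2.68, so the second chemist holds, and the first chemist's picture of living chains fits this flask early: at 4.00 h, D is 47.5% of the L charged and G 15.8%. At 40.0 h, with E at 89%, this flask's odds read 1.63, giving 2.63 for the last ends, and its average lies between that and 2.83; the neighbour flask with 20 mol% of L ended with E at 56% and odds of 1.02, and its average of 2.27 lies between 2.02 and 2.83.

All constants are those of an exercise; the rest is arithmetic.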